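**Retrosynthetic overview**
1. Remove the acetate. The CH2OH arm comes from NaIO4/NaBH4 truncation of a 1,2-dihydroxyethyl arm, so the carbinol carbon of D-glycerate ends as C-10 after it has set the quaternary centre.
2. The oxirane (second ring formed) comes from hydroxyl-directed VO(acac)2/tBuOOH epoxidation of a 2-aryl allylic alcohol (A(1,2) strain, erythro).
3. The 1,1-disubstituted alkene comes from methylenation of an aryl dioxolanyl ketone. The pentanoate and isobutyrate are installed just before that.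
4. The benzene ring (first ring formed) comes from a [4+2] cycloaddition of a vinylketene silyl acetal with a D-glycerate-derived terminal ynone, followed by loss of MeOH.
5. The ynone comes from methyl (R)-isopropylideneglycerate and HC≡CMgBr. The diene comes from TBSOCH2COCH3 and Ph3P=CHCO2Me.

Assumption: [C@@] in the given SMILES is read as (S) at the oxirane quaternary carbon (priorities O > CH2OAc > ring CH2 > aryl). Labels C-7 to C-10 follow thymol numbering.

**Step 1**
Reactants: 1 methyl (R)-2,2-dimethyl-1,3-dioxolane-4-carboxylate (isopropylidene D-glycerate); 2 ethynylmagnesium bromide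
Product: 4 (R)-1-(2,2-dimethyl-1,3-dioxolan-4-yl)prop-2-yn-1-one, via Weinreb amide 3 (not isolated)
Conditions: MeNH(OMe)·HCl (1.5 equiv), iPrMgCl (3.0 equiv), THF, −20 °C; then 2 (0.5 M in THF, 2.5 equiv), −20 → 0 °C; inverse quench into cold 1 M aq NaHSO4/Et2O
Reagents that add atoms: N,O-dimethylhydroxylamine hydrochloride, CNOC.Cl (its atoms stay only in 3)
Why: In this Weinreb ketone synthesis the chelated tetrahedral adduct stops the acetylide addition at the ketone, the bought stereocentre never meets base as a free ketone, and the cold acidic quench keeps the released amine protonated so it cannot add to the ynone.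

**Step 2**
Reactants: 5 1-[(tert-butyldimethylsilyl)oxy]propan-2-one; 6 methyl (triphenylphosphoranylidene)acetate
Product: 7 methyl (E)-4-[(tert-butyldimethylsilyl)oxy]-3-methylbut-2-enoate
Conditions: toluene, 90 °C, 16 h; chromatography removes the minor Z isomer
Reagents that add atoms: none
Why: Wittig olefination with a stabilised ylide puts CO2Me trans to the bulkier CH2OTBS group (E), which leaves the CH3 cis to the ester for the next step.

**Step 3**
Reactants: 7 methyl (E)-4-[(tert-butyldimethylsilyl)oxy]-3-methylbut-2-enoate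
Product: 9 1-methoxy-1-(trimethylsilyloxy)-3-{[(tert-butyldimethylsilyl)oxy]methyl}buta-1,3-diene, via lithium dienolate 8 (not isolated)
Conditions: LiN(iPr)2 (commercial solution, 1.1 equiv), THF/DMPU, −78 °C; Me3SiCl, −78 °C → rt; pentane, filter, concentrate, use at once
Reagents that add atoms: chlorotrimethylsilane, C[Si](C)(C)Cl; LiN(iPr)2, [Li+].CC(C)[N-]C(C)C (its lithium stays only in 8)
Why: Ester-directed kinetic γ-deprotonation takes the CH3 that lies syn to the carbonyl, and O-silylation of the extended enolate gives the vinylketene silyl acetal.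

**Step 4**
Reactants: 4 (R)-1-(2,2-dimethyl-1,3-dioxolan-4-yl)prop-2-yn-1-one; 9 1-methoxy-1-(trimethylsilyloxy)-3-{[(tert-butyldimethylsilyl)oxy]methyl}buta-1,3-diene
Product: 11 (R)-(2,2-dimethyl-1,3-dioxolan-4-yl)[2-hydroxy-4-(hydroxymethyl)phenyl]methanone, via ketal cycloadduct 10 (not isolated)
Conditions: toluene, 0 °C → rt, 12 h; then Et3N·3HF, MeCN, rt, 16 h
Reagents that add atoms: none
Why: In this normal-electron-demand Diels–Alder [4+2] cycloaddition the nucleophilic CH2 terminus of the diene bonds to the β-carbon of the ynone ("ortho" rule), so the ketal carbon sits next to the acyl-bearing carbon, and fluoride-triggered loss of the silyl groups and MeOH aromatises the new ring to the 1,2,4-pattern without touching the dioxolane stereocentre.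

**Step 5**
Reactants: 11 (R)-(2,2-dimethyl-1,3-dioxolan-4-yl)[2-hydroxy-4-(hydroxymethyl)phenyl]methanone
Product: 13 2-[(R)-2,2-dimethyl-1,3-dioxolane-4-carbonyl]-5-[(pentanoyloxy)methyl]phenyl 2-methylpropanoate, via benzylic monopentanoate 12 (not isolated)
Conditions: pentanoyl chloride (1.05 equiv), pyridine, CH2Cl2, −20 → 0 °C; then isobutyryl chloride (1.5 equiv), Et3N, DMAP (cat.), 0 °C → rt
Reagents that add atoms: pentanoyl chloride, CCCCC(=O)Cl; isobutyryl chloride, CC(C)C(=O)Cl
Why: In this sequential O-acylation the phenol is hydrogen-bonded to the ortho ketone and inert to acid chloride/pyridine in the cold, so the primary alcohol is esterified first and the phenol reacts only after DMAP/Et3N is added.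

**Step 6**
Reactants: 13 2-[(R)-2,2-dimethyl-1,3-dioxolane-4-carbonyl]-5-[(pentanoyloxy)methyl]phenyl 2-methylpropanoate
Product: 14 2-{1-[(S)-2,2-dimethyl-1,3-dioxolan-4-yl]ethenyl}-5-[(pentanoyloxy)methyl]phenyl 2-methylpropanoate
Conditions: Zn, CH2Br2, TiCl4 (reagent pre-formed in THF, −40 → 5 °C); 13 in CH2Cl2, 0 °C → rt; aq NaHCO3
Reagents that add atoms: dibromomethane, BrCBr
Why: In this Takai–Lombardo methylenation the gem-dimetallic methylene reagent is non-basic and attacks ketones but not esters, so the α-stereocentre is not epimerised (R becomes S only through a change in CIP priorities).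

**Step 7**
Reactants: 14 2-{1-[(S)-2,2-dimethyl-1,3-dioxolan-4-yl]ethenyl}-5-[(pentanoyloxy)methyl]phenyl 2-methylpropanoate
Product: 15 2-[(S)-3,4-dihydroxybut-1-en-2-yl]-5-[(pentanoyloxy)methyl]phenyl 2-methylpropanoate
Conditions: AcOH/H2O (4:1), 40 °C
Reagents that add atoms: none
Why: Mild acid-catalysed acetal hydrolysis frees the diol before any acid-sensitive oxirane exists, and both esters and the alkene tolerate aqueous acetic acid.

**Step 8**
Reactants: 15 2-[(S)-3,4-dihydroxybut-1-en-2-yl]-5-[(pentanoyloxy)methyl]phenyl 2-methylpropanoate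
Product: 16 2-{(S)-2-[(R)-1,2-dihydroxyethyl]oxiran-2-yl}-5-[(pentanoyloxy)methyl]phenyl 2-methylpropanoate
Conditions: VO(acac)2 (5 mol %), tBuOOH (5.5 M in decane, 1.5 equiv), CH2Cl2, 0 °C → rt; chromatography removes the minor threo isomer
Reagents that add atoms: tert-butyl hydroperoxide, CC(C)(C)OO
Why: In this hydroxyl-directed epoxidation the vanadium-bound secondary alkoxide delivers oxygen to the alkene face it sits over, and A(1,2) strain with the geminal aryl group forces the carbinol C–H (not CH2OH) next to the aryl, so (S)-15 gives the erythro epoxy alcohol with (S) configuration at the new quaternary carbon.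

**Step 9**
Reactants: 16 2-{(S)-2-[(R)-1,2-dihydroxyethyl]oxiran-2-yl}-5-[(pentanoyloxy)methyl]phenyl 2-methylpropanoate
Product: 18 2-[(R)-2-(hydroxymethyl)oxiran-2-yl]-5-[(pentanoyloxy)methyl]phenyl 2-methylpropanoate, via epoxy aldehyde 17 (not isolated)
Conditions: NaIO4 (1.5 equiv), THF/pH 7 buffer, 0 °C, 30 min; extract, crude 17 in EtOH; NaBH4 (0.5 equiv), −20 °C, 10 min; aq NH4Cl
Reagents that add atoms: none
Why: Malaprade glycol cleavage removes the spent relay stereocentre and leaves an aldehyde on a quaternary carbon that cannot epimerise, and short cold borohydride reduction takes the aldehyde far faster than the esters or the oxirane (S becomes R only through CIP priorities).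

**Step 10**
Reactants: 18 2-[(R)-2-(hydroxymethyl)oxiran-2-yl]-5-[(pentanoyloxy)methyl]phenyl 2-methylpropanoate
Product: 19 2-[(S)-2-(acetoxymethyl)oxiran-2-yl]-5-[(pentanoyloxy)methyl]phenyl 2-methylpropanoate (target)
Conditions: Ac2O, pyridine, DMAP (cat.), CH2Cl2, 0 °C
Reagents that add atoms: acetic anhydride, CC(=O)OC(C)=O
Why: DMAP-catalysed O-acetylation does not touch the oxirane, and a Payne shift in 18 would be degenerate and give the same enantiomer, so the configuration is safe (R becomes S only through CIP priorities).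

**Compound list**
1 | methyl (R)-2,2-dimethyl-1,3-dioxolane-4-carboxylate | COC(=O)[C@H]1COC(C)(C)O1 | starting material
2 | ethynylmagnesium bromide | C#C[Mg]Br | starting material
3 | (R)-N-methoxy-N,2,2-trimethyl-1,3-dioxolane-4-carboxamide (Weinreb amide, not isolated) | CON(C)C(=O)[C@H]1COC(C)(C)O1 | intermediate
4 | (R)-1-(2,2-dimethyl-1,3-dioxolan-4-yl)prop-2-yn-1-one | C#CC(=O)[C@H]1COC(C)(C)O1 | intermediate
5 | 1-[(tert-butyldimethylsilyl)oxy]propan-2-one | CC(=O)CO[Si](C)(C)C(C)(C)C | starting material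
6 | methyl (triphenylphosphoranylidene)acetate | COC(=O)C=P(c1ccccc1)(c1ccccc1)c1ccccc1 | starting material
7 | methyl (E)-4-[(tert-butyldimethylsilyl)oxy]-3-methylbut-2-enoate | COC(=O)/C=C(\C)CO[Si](C)(C)C(C)(C)C | intermediate
8 | lithium 1-methoxy-3-{[(tert-butyldimethylsilyl)oxy]methyl}buta-1,3-dien-1-olate (lithium dienolate, not isolated) | [Li+].COC([O-])=CC(=C)CO[Si](C)(C)C(C)(C)C | intermediate
9 | 1-methoxy-1-(trimethylsilyloxy)-3-{[(tert-butyldimethylsilyl)oxy]methyl}buta-1,3-diene (ketene acetal geometry irrelevant) | COC(O[Si](C)(C)C)=CC(=C)CO[Si](C)(C)C(C)(C)C | intermediate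
10 | (R)-(2,2-dimethyl-1,3-dioxolan-4-yl){6-methoxy-6-(trimethylsilyloxy)-4-{[(tert-butyldimethylsilyl)oxy]methyl}cyclohexa-1,4-dien-1-yl}methanone (ketal cycloadduct, ketal carbon epimers, not isolated) | COC1(O[Si](C)(C)C)C=C(CO[Si](C)(C)C(C)(C)C)CC=C1C(=O)[C@H]2COC(C)(C)O2 | intermediate
11 | (R)-(2,2-dimethyl-1,3-dioxolan-4-yl)[2-hydroxy-4-(hydroxymethyl)phenyl]methanone | OCc1ccc(C(=O)[C@H]2COC(C)(C)O2)c(O)c1 | intermediate
12 | {4-[(R)-2,2-dimethyl-1,3-dioxolane-4-carbonyl]-3-hydroxyphenyl}methyl pentanoate (not isolated) | CCCCC(=O)OCc1ccc(C(=O)[C@H]2COC(C)(C)O2)c(O)c1 | intermediate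
13 | 2-[(R)-2,2-dimethyl-1,3-dioxolane-4-carbonyl]-5-[(pentanoyloxy)methyl]phenyl 2-methylpropanoate | CCCCC(=O)OCc1ccc(C(=O)[C@H]2COC(C)(C)O2)c(OC(=O)C(C)C)c1 | intermediate
14 | 2-{1-[(S)-2,2-dimethyl-1,3-dioxolan-4-yl]ethenyl}-5-[(pentanoyloxy)methyl]phenyl 2-methylpropanoate | CCCCC(=O)OCc1ccc(C(=C)[C@H]2COC(C)(C)O2)c(OC(=O)C(C)C)c1 | intermediate
15 | 2-[(S)-3,4-dihydroxybut-1-en-2-yl]-5-[(pentanoyloxy)methyl]phenyl 2-methylpropanoate | CCCCC(=O)OCc1ccc(C(=C)[C@H](O)CO)c(OC(=O)C(C)C)c1 | intermediate
16 | 2-{(S)-2-[(R)-1,2-dihydroxyethyl]oxiran-2-yl}-5-[(pentanoyloxy)methyl]phenyl 2-methylpropanoate | CCCCC(=O)OCc1ccc([C@@]2([C@H](O)CO)CO2)c(OC(=O)C(C)C)c1 | intermediate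
17 | 2-[(S)-2-formyloxiran-2-yl]-5-[(pentanoyloxy)methyl]phenyl 2-methylpropanoate (not isolated) | CCCCC(=O)OCc1ccc([C@@]2(C=O)CO2)c(OC(=O)C(C)C)c1 | intermediate
18 | 2-[(R)-2-(hydroxymethyl)oxiran-2-yl]-5-[(pentanoyloxy)methyl]phenyl 2-methylpropanoate | CCCCC(=O)OCc1ccc([C@@]2(CO)CO2)c(OC(=O)C(C)C)c1 | intermediate
19 | 2-[(S)-2-(acetoxymethyl)oxiran-2-yl]-5-[(pentanoyloxy)methyl]phenyl 2-methylpropanoate | CCCCC(=O)OCc1ccc([C@@]2(COC(C)=O)CO2)c(OC(=O)C(C)C)c1 | target

**Step count**
- Total steps: 10.
- Longest linear sequence: 9 steps (5 → 19, steps 2 to 10).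

**Three steps most likely to fail**

*Step 4 (cycloaddition and aromatisation).* The terminal ynone may polymerise, or it may stop at a vinylogous Michael adduct.
- The fallback keeps the cycloaddition but uses an alkene dienophile and aromatises afterwards by dehydrogenation. It sets out from 3 (worked up and isolated this time) and 9, and comes back at 11.
- Vinylmagnesium bromide converts 3 into (R)-1-(2,2-dimethyl-1,3-dioxolan-4-yl)prop-2-en-1-one F1. At room temperature F1 and 9 undergo a [4+2] cycloaddition with the same regiochemistry to give the cyclohexene ketal cycloadduct F2.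
- Dilute citric acid unmasks the enolised 6-acylcyclohex-2-enone F3. DDQ in dioxane dehydrogenates this to the silyl-protected hydroxyaryl ketone F4, and Et3N·3HF then gives 11.

*Step 6 (methylenation).* The ketone is hindered, and the ortho ester may interfere.
- The fallback replaces the one-step carbonyl methylenation by addition and elimination on an ester-free substrate, and moves the acylations to afterwards. It sets out from 11 and comes back at 14.
- Et3SiCl/imidazole gives the bis(triethylsilyl) ether ketone F5. Me3SiCH2Li/CeCl3 at −78 °C adds without enolisation to give the β-hydroxysilane F6. KH in THF effects Peterson elimination to the bis(triethylsilyl) ether alkene F7, and Et3N·3HF gives the alkenyl phenol benzyl alcohol F8.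
- Isobutyryl chloride under Schotten–Baumann conditions (aq NaOH/CH2Cl2, Bu4NHSO4) esterifies only the phenoxide to give the hydroxymethyl aryl isobutyrate F9. Pentanoyl chloride/pyridine then gives 14.

*Step 8 (directed epoxidation).* The 1,2-diol may bind the metal through both oxygens, which would erode selectivity or promote opening of the benzylic oxirane.
- The fallback removes the chelating diol by a protecting-group detour, so that a single alkoxide directs the oxidation. It sets out from 15 and comes back at 16.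
- Et3SiCl (1.0 equiv)/2,6-lutidine at −40 °C silylates only the primary hydroxyl to give the primary triethylsilyl ether F10.
- VO(acac)2/tBuOOH then gives the silylated epoxy alcohol F11. Any minor diastereomer is separable here because the bought stereocentre is still present. Et3N·3HF at 0 °C returns 16.

**Further compounds**
F1 | step 4 | (R)-1-(2,2-dimethyl-1,3-dioxolan-4-yl)prop-2-en-1-one | C=CC(=O)[C@H]1COC(C)(C)O1
F2 | step 4 | cyclohexene ketal cycloadduct: (R)-(2,2-dimethyl-1,3-dioxolan-4-yl){2-methoxy-2-(trimethylsilyloxy)-4-{[(tert-butyldimethylsilyl)oxy]methyl}cyclohex-3-en-1-yl}methanone (ring epimers) | COC1(O[Si](C)(C)C)C=C(CO[Si](C)(C)C(C)(C)C)CCC1C(=O)[C@H]2COC(C)(C)O2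
F3 | step 4 | enolised 6-acylcyclohex-2-enone: 6-[(R)-2,2-dimethyl-1,3-dioxolane-4-carbonyl]-3-{[(tert-butyldimethylsilyl)oxy]methyl}cyclohex-2-en-1-one | O=C1C=C(CO[Si](C)(C)C(C)(C)C)CCC1C(=O)[C@H]2COC(C)(C)O2
F4 | step 4 | silyl-protected hydroxyaryl ketone: (R)-(2,2-dimethyl-1,3-dioxolan-4-yl)(4-{[(tert-butyldimethylsilyl)oxy]methyl}-2-hydroxyphenyl)methanone | CC(C)(C)[Si](C)(C)OCc1ccc(C(=O)[C@H]2COC(C)(C)O2)c(O)c1
F5 | step 6 | bis(triethylsilyl) ether ketone | CC[Si](CC)(CC)OCc1ccc(C(=O)[C@H]2COC(C)(C)O2)c(O[Si](CC)(CC)CC)c1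
F6 | step 6 | β-hydroxysilane (carbinol epimers) | CC[Si](CC)(CC)OCc1ccc(C(O)(C[Si](C)(C)C)[C@H]2COC(C)(C)O2)c(O[Si](CC)(CC)CC)c1
F7 | step 6 | bis(triethylsilyl) ether alkene | CC[Si](CC)(CC)OCc1ccc(C(=C)[C@H]2COC(C)(C)O2)c(O[Si](CC)(CC)CC)c1
F8 | step 6 | alkenyl phenol benzyl alcohol: 2-{1-[(S)-2,2-dimethyl-1,3-dioxolan-4-yl]ethenyl}-5-(hydroxymethyl)phenol | OCc1ccc(C(=C)[C@H]2COC(C)(C)O2)c(O)c1
F9 | step 6 | hydroxymethyl aryl isobutyrate: 2-{1-[(S)-2,2-dimethyl-1,3-dioxolan-4-yl]ethenyl}-5-(hydroxymethyl)phenyl 2-methylpropanoate | OCc1ccc(C(=C)[C@H]2COC(C)(C)O2)c(OC(=O)C(C)C)c1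
F10 | step 8 | primary triethylsilyl ether of 15 | CCCCC(=O)OCc1ccc(C(=C)[C@H](O)CO[Si](CC)(CC)CC)c(OC(=O)C(C)C)c1
F11 | step 8 | silylated epoxy alcohol (primary triethylsilyl ether of 16) | CCCCC(=O)OCc1ccc([C@@]2([C@H](O)CO[Si](CC)(CC)CC)CO2)c(OC(=O)C(C)C)c1
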